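| flask | free monomer | transfer agent | initiator | remark | time |
|---|---|---|---|---|---|
| north | 0.14 M | 1 mM | 2.5 mM | run made earlier |  |
| north-east | 0.22 M | 1 mM | 2.5 mM | run made earlier |  |
| south-west | 0.10 M | 1.5 mM | 2.5 mM | run made earlier |  |
| flask | 0.10 M | 1.00 mM | 2.5 mM |  | 2.5 d |

- north (time / h: monomer in chains / %, free monomer / %): 2.50: 4.7, 95.1; 8.00: 12.7, 88.5; 12.0: 18.5, 80.7; 20.0: 29.0, 71.7; 30.0: 36.7, 63.4; 40.0: 46.5, 55.2
- north-east (time / h: monomer in chains / %, free monomer / %): 6.00: 10.0, 90.0; 12.0: 21.6, 80.4; 20.0: 26.5, 71.1; 25.0: 35.2, 65.6; 30.0: 39.8, 60.8; 40.0: 47.1, 54.5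
- south-west (time / h: monomer in chains / %, free monomer / %): 3.00: 3.2, 95.3; 5.00: 6.8, 93.7; 10.0: 13.0, 86.7; 20.0: 23.2, 76.6; 40.0: 36.4, 61.7

(each reading ± 1 percentage point)

- the average divides the monomer in chains by the number of chains begun, living and dead together
- the earlier runs do not show the number of chains; that part of a forecast is a guess

* whether the average number of monomer units in a chain (chains begun, living or dead) reaches 10 by 2.5 d (no / yes)
* average number of monomer units in a chain (chains begun, living or dead) at 2.5 d

**Easy step.** Free monomer is the easy part. North and north-east, charged at 0.14 M and 0.22 M, keep 55.2% and 54.5% at 40.0 h, equal within the scatter, so the loss reads as pseudo-first-order. The flask shares their agent and initiator charges, so it is reckoned on their curve. North's slope k between 20.0 h and 40.0 h is 0.0131 h⁻¹, which takes the flask to 42.5% free monomer at 2.5 d.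

**The neighbour.** South-west has the flask's monomer and initiator charges but 1.5 mM of agent against 1.00 mM. At 40.0 h it keeps 61.7%, more than north's 55.2%. North differs from south-west in monomer charge as well, but north and north-east, with different monomer charges, kept equal percentages within the scatter, so the gap is read as the agent's. More agent thus goes with a slower run, and the agent reads as a stopper of growing chains, not a starter of new ones.

**Chain floor.** The chain count stays a guess, but on that reading chains begun stay within the initiator charge. The flask's reacted monomer over 2.5 mM gives 23.0: this is ℓ, free monomer reacted per initiator charged. This reckoning therefore puts the length at ℓ or somewhat above, beyond 10.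

**The result.** The forecast answers yes with 21 units, below this floor, and says “The chain count is the guess”. The flask gives yes and 26.2 units.

    free monomer + initiator → spent initiator (k = 0.00460 M⁻¹ min⁻¹)
    free monomer + living end → monomer in chains + living end, rate k2*[living end]*[free monomer] (k = 0.190 M⁻¹ min⁻¹)
    free monomer + initiator → living end + monomer in chains (k = 0.0420 M⁻¹ min⁻¹)
    living end + transfer agent → dead chain (kL = 1.50 M⁻¹ min⁻¹)

**Two fates.** Initiator enters chains 9.1 times as fast as it becomes spent initiator, at 0.978 d. The flask's ℓ, now 23.7 with 41% free monomer left, raised by that split gives 26.3 units over 2.25 mM of living ends and dead chains. South-west's ℓ at 40.0 h, 15.3, reads with the same split as 17.0 units.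

The numbers in the tables were generated by integration for an exercise, and the scatter is random.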